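## Retrosynthetic overview

- The fourteen-membered ring and the γ-lactone close last, in one step: intramolecular indium Barbier allylation forming C1–C2, then lactonisation.
- The open chain is built on a preformed cis-3,6-disubstituted 1,2-dioxane: C12=C13 by a Z-selective Wittig reaction of its methyl ketone, C6–C7 by a catalyst-controlled alkylzinc addition to its aldehyde.
- The dioxane keto-aldehyde comes from ozonolysis of 1,5-dimethyl-2,3-dioxabicyclo[2.2.2]oct-5-ene.
- Key step: this bicycle is made from 1,3-dimethylcyclohexa-1,3-diene and triplet O2 in an aminium-initiated radical-cation chain. Both C–O bonds of the peroxide (C8–O, C11–O) form there, locked cis.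
- Ring order: six-membered carbocyclic template (later cut open) → 1,2-dioxane → fourteen-membered carbocycle and γ-lactone together.

Assumption: atoms are labelled with cembrane numbers of the target (C1/C2 lactone fusion with O on C2, C3=C4, C7 OAc, C8 and C11 peroxide carbons, C12=C13, C15–C17 acrylate unit, C18–C20 methyls).
Assumption: (2E)-3-methylpent-2-en-4-yn-1-ol is bought as the pure E isomer.
Assumption: the silyl ether 14 is counted by its 3-bromopropan-1-ol core (five non-hydrogen atoms), the silyl group being a protecting group.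

## Route

Step 1
Reactants: 1 3-methylcyclohex-2-en-1-one
Product: 2 5-methylcyclohexa-1,5-dien-1-yl trifluoromethanesulfonate
Conditions: LiN(iPr)2, THF, −78 °C; PhNTf2, −78 °C to rt
Reagents that add atoms: N-phenylbis(trifluoromethanesulfonimide), O=S(=O)(N(c1ccccc1)S(=O)(=O)C(F)(F)F)C(F)(F)F
Why: Kinetic deprotonation at C6 of the enone gives the cross-conjugated lithium dienolate, which is O-sulfonylated (enol triflate formation) to the 2-triflyloxy-1,3-diene; no stereocentre is formed.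

Step 2
Reactants: 2 5-methylcyclohexa-1,5-dien-1-yl trifluoromethanesulfonate
Product: 3 1,3-dimethylcyclohexa-1,3-diene
Conditions: MeMgBr, Fe(acac)3 (5 mol %), THF/NMP, −30 to 0 °C
Reagents that add atoms: methylmagnesium bromide, C[Mg]Br
Why: Fe(acac)3-catalysed Kumada-type cross-coupling of the alkenyl triflate replaces OTf by methyl without moving the diene; no stereocentre is formed.

Step 3
Reactants: 3 1,3-dimethylcyclohexa-1,3-diene
Product: 4 rac-(1S,4R)-1,5-dimethyl-2,3-dioxabicyclo[2.2.2]oct-5-ene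
Conditions: O2 (1 atm), (4-BrC6H4)3N•+ SbCl6− (5 mol %), CH2Cl2, −78 °C, dark
Reagents that add atoms: dioxygen, O=O
Why: Aminium-initiated radical-cation chain oxygenation (Barton type): the diene radical cation captures triplet O2 at a diene terminus, the distonic peroxyl radical cation closes onto the other terminus and passes the hole to the next diene, so both peroxide C–O bonds (C8–O and C11–O) form in radical steps and the bicycle fixes them cis (racemate).

Step 4
Reactants: 4 rac-(1S,4R)-1,5-dimethyl-2,3-dioxabicyclo[2.2.2]oct-5-ene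
Product: 5 rac-(3S,6R)-6-acetyl-3-methyl-1,2-dioxane-3-carbaldehyde
Conditions: O3, CH2Cl2, −78 °C; Me2S, −78 °C to rt
Reagents that add atoms: ozone, [O-][O+]=O
Why: Ozonolysis with reductive work-up cuts only the C=C bridge and leaves the dialkyl peroxide, giving the cis-3,6-disubstituted 1,2-dioxane with C7 as aldehyde and C12 as methyl ketone; both stereocentres are untouched.

Step 5
Reactants: 6 (2E)-3-methylpent-2-en-4-yn-1-ol
Product: 8 (3E)-5,5-dimethoxy-3-methylpent-3-en-1-yne, via enynal 7 (not isolated)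
Conditions: MnO2, CH2Cl2, rt; filter; HC(OMe)3, MeOH, PPTS (cat.), rt
Reagents that add atoms: trimethyl orthoformate, COC(OC)OC; methanol, CO
Why: Allylic oxidation with MnO2 keeps the E geometry and the volatile enynal is acetalised directly in the filtrate by acid-catalysed exchange with the orthoformate; no stereocentre.

Step 6
Reactants: 8 (3E)-5,5-dimethoxy-3-methylpent-3-en-1-yne
Product: 9 (3E)-5,5-dimethoxy-3-methylpenta-1,3-diene
Conditions: H2 (1 atm), Pd/CaCO3–Pb(OAc)2 (Lindlar), quinoline, pentane, 0 °C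
Reagents that add atoms: none
Why: Lindlar semi-hydrogenation stops the terminal alkyne at the vinyl stage while the trisubstituted E-alkene is inert; no stereocentre.

Step 7
Reactants: 5 rac-(3S,6R)-6-acetyl-3-methyl-1,2-dioxane-3-carbaldehyde; 9 (3E)-5,5-dimethoxy-3-methylpenta-1,3-diene
Product: 12 (1S,4E)-1-[(3S,6R)-6-acetyl-3-methyl-1,2-dioxan-3-yl]-6,6-dimethoxy-4-methylhex-4-en-1-ol, via alkylborane 10 (not isolated), via dialkylzinc 11 (not isolated)
Conditions: 9, Et2BH (from BH3·SMe2 + Et3B), Et2O, 0 °C; Et2Zn, 0 °C, then vacuum; rac-5, Ti(OiPr)4, (1R,2R)-C6H10(NHTf)2 (8 mol %), toluene, −20 °C; chromatography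
Reagents that add atoms: none
Why: Anti-Markovnikov hydroboration of the vinyl group, boron–zinc exchange and Ti(OiPr)4/bis-sulfonamide-catalysed enantioselective alkylzinc addition (Knochel type) to the aldehyde only: the (1R,2R) ligand directs Si-face attack and sets C7 as S in both enantiomers of 5, so 12 (7S,8S,11R) is separated from its (7S,8R,11S) diastereomer, which also resolves the peroxide (at most half of the material).

Step 8
Reactants: 12 (1S,4E)-1-[(3S,6R)-6-acetyl-3-methyl-1,2-dioxan-3-yl]-6,6-dimethoxy-4-methylhex-4-en-1-ol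
Product: 13 (1S,4E)-1-[(3S,6R)-6-acetyl-3-methyl-1,2-dioxan-3-yl]-6,6-dimethoxy-4-methylhex-4-en-1-yl acetate
Conditions: AcCl, pyridine, CH2Cl2, 0 °C
Reagents that add atoms: acetyl chloride, CC(Cl)=O
Why: O-acylation of the hindered secondary alcohol in pyridine, a base too weak to start Kornblum–DeLaMare fragmentation of the α-peroxy ketone; C7 keeps its configuration.

Step 9
Reactants: 14 (3-bromopropoxy)(tert-butyl)dimethylsilane
Product: 15 {3-[(tert-butyldimethylsilyl)oxy]propyl}triphenylphosphonium bromide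
Conditions: PPh3, MeCN, 80 °C
Reagents that add atoms: triphenylphosphine, c1ccc(cc1)P(c1ccccc1)c1ccccc1
Why: SN2 quaternisation of PPh3 by the primary bromide gives the Wittig salt.

Step 10
Reactants: 13 (1S,4E)-1-[(3S,6R)-6-acetyl-3-methyl-1,2-dioxan-3-yl]-6,6-dimethoxy-4-methylhex-4-en-1-yl acetate; 15 {3-[(tert-butyldimethylsilyl)oxy]propyl}triphenylphosphonium bromide
Product: 18 (1S,4E)-1-{(3S,6R)-6-[(2Z)-5-hydroxypent-2-en-2-yl]-3-methyl-1,2-dioxan-3-yl}-6,6-dimethoxy-4-methylhex-4-en-1-yl acetate, via ylide 16 (not isolated), via silyl ether 17 (not isolated)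
Conditions: 15, KN(SiMe3)2, THF, −78 °C; 13, −78 to −30 °C; then MeOH, CSA, 0 °C
Reagents that add atoms: none
Why: Wittig olefination of an α-oxygenated methyl ketone with a non-stabilised ylide (Still's Z-selective variant) puts the oxygen-bearing C11 cis to the new chain, giving the 12Z alkene, at −78 °C where carbonyl addition outruns deprotonation at C11; acidic methanol then removes the silyl ether and keeps the dimethyl acetal.

Step 11
Reactants: 18 (1S,4E)-1-{(3S,6R)-6-[(2Z)-5-hydroxypent-2-en-2-yl]-3-methyl-1,2-dioxan-3-yl}-6,6-dimethoxy-4-methylhex-4-en-1-yl acetate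
Product: 19 (1S,4E)-1-{(3S,6R)-3-methyl-6-[(2Z)-5-oxopent-2-en-2-yl]-1,2-dioxan-3-yl}-6,6-dimethoxy-4-methylhex-4-en-1-yl acetate
Conditions: Dess–Martin periodinane, NaHCO3, CH2Cl2, 0 °C
Reagents that add atoms: none
Why: Buffered Dess–Martin oxidation gives the β,γ-unsaturated aldehyde without base, so the Z-alkene does not move into conjugation; the aldehyde is used at once.

Step 12
Reactants: 19 (1S,4E)-1-{(3S,6R)-3-methyl-6-[(2Z)-5-oxopent-2-en-2-yl]-1,2-dioxan-3-yl}-6,6-dimethoxy-4-methylhex-4-en-1-yl acetate; 20 methyl prop-2-ynoate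
Product: 22 methyl (5Z)-6-{(3R,6S)-6-[(1S,4E)-1-acetoxy-6,6-dimethoxy-4-methylhex-4-en-1-yl]-6-methyl-1,2-dioxan-3-yl}-3-hydroxy-2-methylidenehept-5-enoate, via vinylalane 21 (not isolated)
Conditions: iBu2AlH, NMO, THF, 0 °C; 20; then 19, 0 °C to rt; aq. citric acid
Reagents that add atoms: none
Why: Vinylalumination, a non-basic Morita–Baylis–Hillman equivalent: hydride adds 1,4 to the propiolate and the α-aluminated acrylate adds to the aldehyde; the carbinol centre forms as a mixture and is erased in the next step.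

Step 13
Reactants: 22 methyl (5Z)-6-{(3R,6S)-6-[(1S,4E)-1-acetoxy-6,6-dimethoxy-4-methylhex-4-en-1-yl]-6-methyl-1,2-dioxan-3-yl}-3-hydroxy-2-methylidenehept-5-enoate
Product: 23 methyl (2Z,5Z)-6-{(3R,6S)-6-[(1S,4E)-1-acetoxy-6,6-dimethoxy-4-methylhex-4-en-1-yl]-6-methyl-1,2-dioxan-3-yl}-2-(bromomethyl)hepta-2,5-dienoate
Conditions: NBS, Me2S, CH2Cl2, −20 to 0 °C
Reagents that add atoms: N-bromosuccinimide, O=C1CCC(=O)N1Br
Why: Corey–Kim-type bromination of the Baylis–Hillman alcohol proceeds with SN2′ transposition to the favoured (Z)-2-(bromomethyl)enoate and removes the carbinol stereocentre.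

Step 14
Reactants: 23 methyl (2Z,5Z)-6-{(3R,6S)-6-[(1S,4E)-1-acetoxy-6,6-dimethoxy-4-methylhex-4-en-1-yl]-6-methyl-1,2-dioxan-3-yl}-2-(bromomethyl)hepta-2,5-dienoate
Product: 24 methyl (2Z,5Z)-6-{(3R,6S)-6-[(1S,4E)-1-acetoxy-4-methyl-6-oxohex-4-en-1-yl]-6-methyl-1,2-dioxan-3-yl}-2-(bromomethyl)hepta-2,5-dienoate
Conditions: Amberlyst-15, acetone/H2O (20:1), rt
Reagents that add atoms: water, O
Why: Mild acid hydrolysis of the allylic dimethyl acetal frees the E-enal while the allylic bromide, acetate and peroxide survive.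

Step 15
Reactants: 24 methyl (2Z,5Z)-6-{(3R,6S)-6-[(1S,4E)-1-acetoxy-4-methyl-6-oxohex-4-en-1-yl]-6-methyl-1,2-dioxan-3-yl}-2-(bromomethyl)hepta-2,5-dienoate
Product: 26 (1S,2S,3E,7S,8S,11R,12Z)-7-acetoxy-8,11-epidioxycembra-3,12,15(17)-trien-16,2-olide (CNP0238885.10), via hydroxy ester 25 (not isolated)
Conditions: In powder, THF/H2O (3:1), 1 mM (syringe pump), rt; then TsOH·H2O (cat.), CH2Cl2, rt
Reagents that add atoms: none
Why: Intramolecular indium Barbier allylation at high dilution forms C1–C2 through a chair transition state of the (Z)-allylindium (syn adduct, hence the cis lactone after acid-catalysed lactonisation), while the sense of C1/C2 relative to the dioxane rests on transannular substrate control that cannot be predicted with confidence, the (1S,2S) isomer being separable from the other cis-lactone.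

## Compound list

1 | 3-methylcyclohex-2-en-1-one | CC1=CC(=O)CCC1 | starting material
2 | 5-methylcyclohexa-1,5-dien-1-yl trifluoromethanesulfonate | CC1=CC(OS(=O)(=O)C(F)(F)F)=CCC1 | intermediate
3 | 1,3-dimethylcyclohexa-1,3-diene | CC1=CC(C)=CCC1 | intermediate
4 | rac-(1S,4R)-1,5-dimethyl-2,3-dioxabicyclo[2.2.2]oct-5-ene (racemate; the enantiomer carried on is drawn) | CC1=C[C@]2(C)CC[C@H]1OO2 | intermediate
5 | rac-(3S,6R)-6-acetyl-3-methyl-1,2-dioxane-3-carbaldehyde (cis; racemate; the enantiomer carried on is drawn) | O=C[C@]1(C)CC[C@@H](OO1)C(C)=O | intermediate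
6 | (2E)-3-methylpent-2-en-4-yn-1-ol | C#C/C(C)=C/CO | starting material
7 | (2E)-3-methylpent-2-en-4-ynal | C#C/C(C)=C/C=O | intermediate
8 | (3E)-5,5-dimethoxy-3-methylpent-3-en-1-yne | C#C/C(C)=C/C(OC)OC | intermediate
9 | (3E)-5,5-dimethoxy-3-methylpenta-1,3-diene | C=C/C(C)=C/C(OC)OC | intermediate
10 | diethyl[(3E)-5,5-dimethoxy-3-methylpent-3-en-1-yl]borane | CCB(CC)CC/C(C)=C/C(OC)OC | intermediate
11 | bis[(3E)-5,5-dimethoxy-3-methylpent-3-en-1-yl]zinc | COC(OC)/C=C(\C)CC[Zn]CC/C(C)=C/C(OC)OC | intermediate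
12 | (1S,4E)-1-[(3S,6R)-6-acetyl-3-methyl-1,2-dioxan-3-yl]-6,6-dimethoxy-4-methylhex-4-en-1-ol | COC(OC)/C=C(\C)CC[C@H](O)[C@]1(C)CC[C@@H](OO1)C(C)=O | intermediate
13 | (1S,4E)-1-[(3S,6R)-6-acetyl-3-methyl-1,2-dioxan-3-yl]-6,6-dimethoxy-4-methylhex-4-en-1-yl acetate | COC(OC)/C=C(\C)CC[C@H](OC(C)=O)[C@]1(C)CC[C@@H](OO1)C(C)=O | intermediate
14 | (3-bromopropoxy)(tert-butyl)dimethylsilane | CC(C)(C)[Si](C)(C)OCCCBr | starting material
15 | {3-[(tert-butyldimethylsilyl)oxy]propyl}triphenylphosphonium bromide | CC(C)(C)[Si](C)(C)OCCC[P+](c1ccccc1)(c1ccccc1)c1ccccc1.[Br-] | intermediate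
16 | {3-[(tert-butyldimethylsilyl)oxy]propylidene}triphenylphosphorane | CC(C)(C)[Si](C)(C)OCCC=P(c1ccccc1)(c1ccccc1)c1ccccc1 | intermediate
17 | (1S,4E)-1-[(3S,6R)-6-{(2Z)-5-[(tert-butyldimethylsilyl)oxy]pent-2-en-2-yl}-3-methyl-1,2-dioxan-3-yl]-6,6-dimethoxy-4-methylhex-4-en-1-yl acetate | COC(OC)/C=C(\C)CC[C@H](OC(C)=O)[C@]1(C)CC[C@@H](OO1)/C(C)=C\CCO[Si](C)(C)C(C)(C)C | intermediate
18 | (1S,4E)-1-{(3S,6R)-6-[(2Z)-5-hydroxypent-2-en-2-yl]-3-methyl-1,2-dioxan-3-yl}-6,6-dimethoxy-4-methylhex-4-en-1-yl acetate | COC(OC)/C=C(\C)CC[C@H](OC(C)=O)[C@]1(C)CC[C@@H](OO1)/C(C)=C\CCO | intermediate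
19 | (1S,4E)-1-{(3S,6R)-3-methyl-6-[(2Z)-5-oxopent-2-en-2-yl]-1,2-dioxan-3-yl}-6,6-dimethoxy-4-methylhex-4-en-1-yl acetate | COC(OC)/C=C(\C)CC[C@H](OC(C)=O)[C@]1(C)CC[C@@H](OO1)/C(C)=C\CC=O | intermediate
20 | methyl prop-2-ynoate | C#CC(=O)OC | starting material
21 | methyl 2-[bis(2-methylpropyl)alumanyl]prop-2-enoate | C=C(C(=O)OC)[Al](CC(C)C)CC(C)C | intermediate
22 | methyl (5Z)-6-{(3R,6S)-6-[(1S,4E)-1-acetoxy-6,6-dimethoxy-4-methylhex-4-en-1-yl]-6-methyl-1,2-dioxan-3-yl}-3-hydroxy-2-methylidenehept-5-enoate (both C3 epimers) | COC(OC)/C=C(\C)CC[C@H](OC(C)=O)[C@]1(C)CC[C@@H](OO1)/C(C)=C\CC(O)C(=C)C(=O)OC | intermediate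
23 | methyl (2Z,5Z)-6-{(3R,6S)-6-[(1S,4E)-1-acetoxy-6,6-dimethoxy-4-methylhex-4-en-1-yl]-6-methyl-1,2-dioxan-3-yl}-2-(bromomethyl)hepta-2,5-dienoate | COC(OC)/C=C(\C)CC[C@H](OC(C)=O)[C@]1(C)CC[C@@H](OO1)/C(C)=C\C/C=C(\CBr)C(=O)OC | intermediate
24 | methyl (2Z,5Z)-6-{(3R,6S)-6-[(1S,4E)-1-acetoxy-4-methyl-6-oxohex-4-en-1-yl]-6-methyl-1,2-dioxan-3-yl}-2-(bromomethyl)hepta-2,5-dienoate | O=C/C=C(\C)CC[C@H](OC(C)=O)[C@]1(C)CC[C@@H](OO1)/C(C)=C\C/C=C(\CBr)C(=O)OC | intermediate
25 | methyl 2-[(1S,2S,3E,7S,8S,11R,12Z)-7-acetoxy-2-hydroxy-4,8,12-trimethyl-8,11-epidioxycyclotetradeca-3,12-dien-1-yl]prop-2-enoate (cembrane numbering) | O[C@H]1/C=C(\C)CC[C@H](OC(C)=O)[C@]2(C)CC[C@@H](OO2)/C(C)=C\C[C@H]1C(=C)C(=O)OC | intermediate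
26 | (1S,2S,3E,7S,8S,11R,12Z)-7-acetoxy-8,11-epidioxycembra-3,12,15(17)-trien-16,2-olide (CNP0238885.10) | C=C1C(=O)O[C@H]2/C=C(\C)CC[C@H](OC(C)=O)[C@]3(C)CC[C@@H](OO3)/C(C)=C\C[C@@H]12 | target

## Step count and risks

Total step count: 15. Longest linear sequence: 12 (steps 1–4, 7, 8, 10–15).

The three steps most likely to fail are steps 3, 10 and 15. Step 7 is also limited to half of the material because it resolves the racemate, and it exposes the peroxide to Et2Zn and Ti(OiPr)4.

Step 3. The aminium-initiated chain may be outrun by radical-cation dimerisation of the small diene. The fallback sets out from 3 and returns to 4 through a different oxygenation manifold: tetraphenylporphyrin-sensitised photooxygenation (O2, visible light, CH2Cl2, −30 °C), in which singlet oxygen adds across the cisoid diene in a concerted [4+2] fashion. The same racemic bicycle 4 results and no new compound is made.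

Step 10. The ylide may act as a base on the α-peroxy ketone (Kornblum–DeLaMare fragmentation or loss of the cis relationship at C11), or give poor Z-selectivity. The fallback sets out from 13 and returns at 18 without any ylide. B-[(2E)-3-(trimethylsilyl)prop-2-en-1-yl]-9-borabicyclo[3.3.1]nonane (from allyltrimethylsilane, s-BuLi/TMEDA, then B-methoxy-9-BBN and BF3·OEt2) allylborates the ketone through a closed chair, without enolisation, to give the anti β-hydroxysilane F1. KN(SiMe3)2 (THF, −78 °C) then triggers a stereospecific syn-Peterson elimination to the (Z)-diene F2. Hydroboration of the terminal vinyl group with 9-BBN and oxidation with NaBO3·4H2O gives 18.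

Step 15. Indium metal may attack the O–O bond, or the tether may fold to the wrong aldehyde face. The fallback sets out from 22 and returns at 25 through a metal-free, catalyst-controlled closure. Acetylation (Ac2O, pyridine, DMAP) gives the Baylis–Hillman acetate F3. SN2′ borylation with B2pin2 (CuCl, LiCl, KOAc, DMF, rt) gives the 2-(methoxycarbonyl)allylboronate F4, and Amberlyst-15 in wet acetone frees the enal F5. Intramolecular allylboration at high dilution is then catalysed by the chiral phosphoric acid TRIP (toluene, rt), with the enantiomer chosen by screening so that the catalyst selects the aldehyde face. Aqueous work-up gives the syn hydroxy ester 25, which lactonises to 26 as in step 15.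

Further compounds
F0 | step 3 | none | none
F1 | step 10 | (1S,4E)-1-{(3S,6R)-6-[2-hydroxy-3-(trimethylsilyl)pent-4-en-2-yl]-3-methyl-1,2-dioxan-3-yl}-6,6-dimethoxy-4-methylhex-4-en-1-yl acetate (anti at the two new centres, which are left open in the SMILES) | COC(OC)/C=C(\C)CC[C@H](OC(C)=O)[C@]1(C)CC[C@@H](OO1)C(C)(O)C(C=C)[Si](C)(C)C
F2 | step 10 | (1S,4E)-1-{(3S,6R)-3-methyl-6-[(2Z)-penta-2,4-dien-2-yl]-1,2-dioxan-3-yl}-6,6-dimethoxy-4-methylhex-4-en-1-yl acetate | COC(OC)/C=C(\C)CC[C@H](OC(C)=O)[C@]1(C)CC[C@@H](OO1)/C(C)=C\C=C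
F3 | step 15 | methyl (5Z)-3-acetoxy-6-{(3R,6S)-6-[(1S,4E)-1-acetoxy-6,6-dimethoxy-4-methylhex-4-en-1-yl]-6-methyl-1,2-dioxan-3-yl}-2-methylidenehept-5-enoate (both C3 epimers) | COC(OC)/C=C(\C)CC[C@H](OC(C)=O)[C@]1(C)CC[C@@H](OO1)/C(C)=C\CC(OC(C)=O)C(=C)C(=O)OC
F4 | step 15 | methyl (2E,5Z)-6-{(3R,6S)-6-[(1S,4E)-1-acetoxy-6,6-dimethoxy-4-methylhex-4-en-1-yl]-6-methyl-1,2-dioxan-3-yl}-2-[(4,4,5,5-tetramethyl-1,3,2-dioxaborolan-2-yl)methyl]hepta-2,5-dienoate | COC(OC)/C=C(\C)CC[C@H](OC(C)=O)[C@]1(C)CC[C@@H](OO1)/C(C)=C\C/C=C(\CB2OC(C)(C)C(C)(C)O2)C(=O)OC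
F5 | step 15 | methyl (2E,5Z)-6-{(3R,6S)-6-[(1S,4E)-1-acetoxy-4-methyl-6-oxohex-4-en-1-yl]-6-methyl-1,2-dioxan-3-yl}-2-[(4,4,5,5-tetramethyl-1,3,2-dioxaborolan-2-yl)methyl]hepta-2,5-dienoate | O=C/C=C(\C)CC[C@H](OC(C)=O)[C@]1(C)CC[C@@H](OO1)/C(C)=C\C/C=C(\CB2OC(C)(C)C(C)(C)O2)C(=O)OC
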